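## Analysis of the target

The target 16 is a 2,2-dimethyl-2H-chromene in which pyran ring B (O1, C2, C3=C4) is fused through C4a–C8a to a fully substituted benzene ring A: C5 carries a 2-(4-hydroxyphenyl)ethyl chain, C6 a methyl ester, C7 a hydroxyl and C8 a 3-methylbut-2-enyl (prenyl) group; these chromene locants are used for the ring-A carbons of all intermediates below. There is no stereocentre (C2 bears two methyl groups) and no alkene of open geometry, so the task is one of connectivity and position only. The sensitive sites are the styrene-like C3=C4 bond with its tertiary allylic aryl ether, the prenyl alkene between two phenolic oxygens (acid closes it to a chroman, electrophiles and oxidants add to it), the electron-rich resorcinol nucleus, and the ester, which is flanked on both sides and hydrogen-bonded to the C7 hydroxyl. The difficulty lies in ring A: six contiguous, different substituents, a prenyl group on the carbon between two oxygens, and a pyran ring that must close onto the C8a oxygen and not the C7 oxygen. Stepwise aromatic substitution gives little control over such a pattern. The strategy rests on the fact that the chain C4a–C8a–C8–prenyl is the carbon skeleton of 6-methylhept-5-en-2-one (6): its methyl carbon is C4a, its carbonyl carbon C8a, its C3 methylene C8, and the remainder is the prenyl chain. C5, C6, C7 and the ester carbon are then the alkylidene carbon, the central carbon and the two carbonyl carbons of alkylidene malonate 5. Ring A can therefore be built as a cyclohexane-1,3-dione in which connectivity places every substituent, and C4a remains the only hydrogen-bearing ring carbon, which leaves a single site for the later pyran annulation.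

## Retrosynthetic reasoning

**16 ⇒ 15.** The last operation frees the remote phenol. In 15 this oxygen is an allyl ether. The group has to survive hot alkoxide during ring construction, which an aryl silyl ether would not. It also has to leave under neutral conditions, because ring B and the prenyl group of 16 tolerate neither strong acid nor hydrogenation.

**15 ⇒ 12 + 13.** Ring B is cut at O1–C2 and C4–C4a, which leads back to resorcylate 12 and enal 13. The forward reaction is a condensation at C4a followed by electrocyclic closure of ortho-quinone methide 14 onto the C8a oxygen. The cut is made here because 12 has only one unsubstituted ring carbon, C4a, and it is ortho to the C8a hydroxyl. The C7 hydroxyl has no free ortho position, so the regiochemistry of the pyran ring is fixed by the substrate.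

**12 ⇒ 10 ⇒ 9.** No skeletal bond is cut; the oxidation level of ring A is lowered. Resorcylate 12 is the dehydrogenation product of cyclohexane-1,3-dione ester 9. The two hydrogens at C5 and C6 are removed through selenide 10 and its selenoxide 11. Going back to a saturated ring turns a hexasubstituted arene into a problem of carbonyl condensation chemistry. The forward step must introduce the double bond without touching the prenyl alkene, which rules out halogen-based aromatisation.

**9 ⇒ 8 ⇒ 5 + 6 (through 7).** The ring of 9 is opened at C7–C8 (retro-Dieckmann) to δ-keto malonate 8, and 8 is cut at C4a–C5 (retro-Michael) to alkylidene malonate 5 and the terminal enolate 7 of ketone 6. This pair of cuts keeps 6 intact, so the prenyl group never has to be attached to a ring. It also gives the C6 ester and the C7 oxygen from the two ester groups of 5. The forward reaction needs enolisation of 6 on its methyl side and conjugate addition of 7 to 5. After that only C8 can reach a malonate ester through a six-membered transition state.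

**5 ⇒ 3 + 4.** The C=C bond of 5 is cut to aldehyde 3 and malonate 4, a Knoevenagel condensation in the forward sense. The acceptor is symmetrical at the malonate carbon, so no alkene geometry arises.

**3 ⇒ 2 ⇒ 1.** Aldehyde 3 comes from ester 2 by partial reduction, and 2 from commercial phenol ester 1 by O-allylation. This short, conventional sequence places the risk of the route in the ring-forming step and the dehydrogenation.

## Alternatives that were turned down

**Alternative 1:** The C5–CH2 bond of the arylethyl chain and the C4a–C4 bond are made on a finished arene.
- Forward key step: a Catellani reaction (palladium catalysis with a strained bicyclic alkene as transient mediator and a carbonate base). Aryl iodide A2 has iodine at the future C4a. It is alkylated at its free ortho C–H by alkyl bromide A3 and then coupled at the ipso carbon with a tertiary allylic alcohol in a terminating Heck reaction, giving A1.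
- For it: it is convergent, forms two C–C bonds in one flask, takes its regiochemistry from the position of the iodine, and needs no oxidation-level change. The oxygen substituent at C8a supplies the single ortho blocking group that the relay requires. On convergence it is stronger than the chosen route.
- Against it: A1 still has hydrogen at C6. The ester must be introduced afterwards at the most hindered ring position, by metalation next to benzylic and allylic C–H bonds. Ring B is not closed either: the E-configured allylic alcohol must be isomerised or ionised with acid next to acid-labile acetal and prenyl groups. A3 is a 2-arylethyl halide and readily loses HBr to a styrene under hot carbonate, and the styrene then competes as Heck acceptor. A2 itself needs a regioselective prenylation between two oxygens.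
- Comparison: the key step solves two of the six positions and leaves the two hardest open, whereas the chosen ring construction fixes all six at once from two acyclic pieces.

**Alternative 2:** The C5–CH2 and C6–CO2Me bonds are made together on an intact chromene through a C5–C6 aryne.
- Forward key step: a hindered lithium amide removes the C5 proton of chlorochromene A5 and chloride is lost. An arylethylmagnesium halide adds at C5, the aryne carbon remote from the alkoxy group, and the C6 arylmagnesium is trapped with a chloroformate to give A4.
- For it: it is a vicinal difunctionalisation with regiochemistry set by the polarisation of an alkoxy-aryne, with ring B and the prenyl group already present. After the key step it is shorter than the chosen route.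
- Against it: A5 is a chlorinated, O-methylated, C8-prenylated chromene whose own synthesis has the regiochemical problems the strategy is meant to avoid. Deprotonation at C5 competes with the benzylic and allylic CH2 of the prenyl group. The C6 arylmetal is flanked on both sides, and excess Grignard reagent consumes the chloroformate. A4 carries a methyl ether at C7, and its cleavage needs a boron trihalide or similar Lewis acid, which would cyclise the ortho-prenyl phenol and attack ring B.
- Comparison: the chosen route delivers the C7 hydroxyl free as a consequence of the Dieckmann closure and starts from bulk chemicals, at the cost of a less convergent ring construction.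

**Alternative 3:** The C5–C6 bond is made by intramolecular aldol condensation of diketo-dioxinone A7.
- Forward key step: with a mild carbonate base the dioxinone carbon next to the lactone carbonyl attacks the arylethyl ketone, the aldol dehydrates, and ring A appears directly as benzodioxinone A6. Methanolysis and the same enal annulation would follow.
- For it: ring A arrives aromatic, so no dehydrogenation is needed next to the prenyl alkene. The conditions are mild, and the acetonide masks both the acid and the C7 oxygen. On functional-group compatibility at the aromatisation stage it is stronger than the chosen route.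
- Against it: A7 must be assembled by successive C-acylations of a dioxinone enolate. The prenyl group must be placed selectively on the carbon between the dioxinone and a ketone, where O-alkylation, dialkylation or linear-versus-branched transfer compete. The polycarbonyl intermediates are labile enol mixtures that can close prematurely or through oxygen to pyranones.
- Comparison: the chosen route reaches its key-step precursor in three conventional steps, and the position of the prenyl group is decided by the structure of 6 rather than by a prenylation. It accepts one selenium-based dehydrogenation in exchange.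

Key step: step 4

Remark on the chemistry: the remote phenol is carried as an allyl ether, because an aryl silyl ether would be cleaved by NaOMe in methanol during the ring closure of step 4; the bond construction is unaffected.

## Route

**Step 1**
Reactants: 1 methyl 3-(4-hydroxyphenyl)propanoate
Product: 2 methyl 3-[4-(allyloxy)phenyl]propanoate
Conditions: allyl bromide, K2CO3, acetone, reflux
Reagents that add atoms: allyl bromide, C=CCBr
Why: Williamson ether synthesis: the phenoxide formed by K2CO3 is O-alkylated by the primary allylic bromide, and the methyl ester is inert to carbonate in acetone.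

**Step 2**
Reactants: 2 methyl 3-[4-(allyloxy)phenyl]propanoate
Product: 3 3-[4-(allyloxy)phenyl]propanal
Conditions: i-Bu2AlH (1.05 equiv), CH2Cl2, −78 °C; MeOH, then aq. potassium sodium tartrate
Reagents that add atoms: none
Why: Partial reduction of an ester: at −78 °C the aluminium hemiacetal formed by one hydride transfer is stable and releases the aldehyde only on work-up, which holds back over-reduction; the allyl ether is untouched.

**Step 3**
Reactants: 3 3-[4-(allyloxy)phenyl]propanal; 4 dimethyl malonate
Product: 5 dimethyl 2-{3-[4-(allyloxy)phenyl]propylidene}malonate
Conditions: piperidine (cat.), AcOH (cat.), toluene, reflux, Dean–Stark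
Reagents that add atoms: none
Why: Knoevenagel condensation through the iminium ion of the aldehyde; azeotropic removal of water drives it, and the symmetrical malonate leaves no alkene geometry to control.

**Step 4**
Reactants: 5 dimethyl 2-{3-[4-(allyloxy)phenyl]propylidene}malonate; 6 6-methylhept-5-en-2-one
Product: 9 methyl trans-2-hydroxy-4-oxo-3-(3-methylbut-2-enyl)-6-{2-[4-(allyloxy)phenyl]ethyl}cyclohex-2-ene-1-carboxylate (racemic), via lithium enolate 7 (not isolated), via Michael adduct 8 (not isolated)
Conditions: LiN(i-Pr)2 (1.05 equiv), THF, −78 °C, add 6; then 5, −78 °C; then NaOMe (2 equiv), MeOH, −78 °C → reflux; cold 1 M HCl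
Reagents that add atoms: none
Why: The hindered amide removes a methyl proton of 6 faster than a methylene proton at −78 °C and gives terminal enolate 7, which adds through its CH2 carbon to the doubly activated β-carbon of 5 (Michael addition, C4a–C5 bond) to give the malonate enolate of 8. With NaOMe in methanol, proton exchange produces the ketone enolate at the methylene that carries the prenyl chain, and this carbon attacks one malonate ester carbonyl (Dieckmann condensation, C7–C8 bond) in a 6-exo-trig closure. Loss of methoxide and deprotonation of the resulting 2-substituted cyclohexane-1,3-dione make the closure irreversible and drive the sequence. The closest known reaction type is the Michael–Dieckmann synthesis of 5-substituted cyclohexane-1,3-diones from malonates and enones, which passes through the same kind of δ-keto malonate; here that intermediate is entered from the ketone-enolate and alkylidene-malonate side. The C5 stereocentre forms without control (racemate); the C6 centre is epimerisable between two carbonyl groups and should settle under methoxide to the trans isomer with both substituents equatorial. Both centres disappear on aromatisation, so neither matters for the target. The step needs methyl-side enolisation of 6, which the kinetic conditions and the lower reactivity of the internal enolate towards a β-substituted acceptor secure, and conjugate addition in preference to proton abstraction from the γ-CH2 of 5, which the low temperature favours. In 8 the regiochemistry of ring closure is fixed, since attack from C4a would give a four-membered ring.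

**Step 5**
Reactants: 9 methyl trans-2-hydroxy-4-oxo-3-(3-methylbut-2-enyl)-6-{2-[4-(allyloxy)phenyl]ethyl}cyclohex-2-ene-1-carboxylate
Product: 10 methyl 2-hydroxy-4-oxo-1-(phenylselanyl)-3-(3-methylbut-2-enyl)-6-{2-[4-(allyloxy)phenyl]ethyl}cyclohex-2-ene-1-carboxylate (PhSe trans to arylethyl; racemic)
Conditions: LiN(i-Pr)2 (2.2 equiv), THF, −78 → 0 °C; PhSeBr (1.0 equiv), −78 °C; aq. NH4Cl
Reagents that add atoms: benzeneselenenyl bromide (PhSeBr), Br[Se]c1ccccc1
Why: α-Selenenylation of a dianion: two equivalents of base give the dione enolate plus the ester-stabilised carbanion at C6, and electrophilic selenium is taken up at this more basic carbon rather than at C8; PhSe enters anti to the C5 side chain and therefore syn to C5–H. Any selenium delivered to C4a instead would lead to the same arene in step 6.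

**Step 6**
Reactants: 10 methyl 2-hydroxy-4-oxo-1-(phenylselanyl)-3-(3-methylbut-2-enyl)-6-{2-[4-(allyloxy)phenyl]ethyl}cyclohex-2-ene-1-carboxylate
Product: 12 methyl 2,4-dihydroxy-3-(3-methylbut-2-enyl)-6-{2-[4-(allyloxy)phenyl]ethyl}benzoate, via selenoxide 11 (not isolated)
Conditions: mCPBA (1.0 equiv), CH2Cl2, −78 °C; then i-Pr2NH, −78 °C → rt
Reagents that add atoms: none
Why: Selenoxide elimination: selenide oxidation is far faster than alkene epoxidation at −78 °C, and 11 undergoes syn elimination with C5–H on warming; the cyclohexadienone formed tautomerises to the arene. i-Pr2NH intercepts PhSeOH before it can add to the prenyl or allyl double bond.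

**Step 7**
Reactants: 12 methyl 2,4-dihydroxy-3-(3-methylbut-2-enyl)-6-{2-[4-(allyloxy)phenyl]ethyl}benzoate; 13 3-methylbut-2-enal
Product: 15 methyl 7-hydroxy-2,2-dimethyl-8-(3-methylbut-2-enyl)-5-{2-[4-(allyloxy)phenyl]ethyl}-2H-chromene-6-carboxylate, via ortho-quinone methide 14 (not isolated)
Conditions: 13 (3 equiv), ethylenediammonium diacetate (20 mol%), toluene, reflux
Reagents that add atoms: none
Why: Amine-salt-catalysed Knoevenagel-type condensation of the enal at C4a (ortho to the C8a hydroxyl, the only unsubstituted ring carbon) with loss of water gives 14, which closes by oxa-6π electrocyclisation to the 2,2-dimethyl-2H-chromene. The chelated C7 hydroxyl has no free ortho carbon and cannot compete.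

**Step 8**
Reactants: 15 methyl 7-hydroxy-2,2-dimethyl-8-(3-methylbut-2-enyl)-5-{2-[4-(allyloxy)phenyl]ethyl}-2H-chromene-6-carboxylate
Product: 16 methyl 7-hydroxy-5-[2-(4-hydroxyphenyl)ethyl]-2,2-dimethyl-8-(3-methylbut-2-enyl)-2H-chromene-6-carboxylate
Conditions: Pd(PPh3)4 (5 mol%), morpholine (10 equiv), THF, rt
Reagents that add atoms: none
Why: Tsuji–Trost-type deallylation: zerovalent palladium ionises the unsubstituted allyl aryl ether to a π-allyl complex of divalent palladium and the phenoxide, and morpholine takes up the allyl group. The C-bound prenyl group cannot ionise, and the cyclic tertiary allylic ether of ring B is too hindered to do so at room temperature.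

## Compound list

1 | methyl 3-(4-hydroxyphenyl)propanoate | COC(=O)CCc1ccc(O)cc1 | starting material
2 | methyl 3-[4-(allyloxy)phenyl]propanoate | COC(=O)CCc1ccc(OCC=C)cc1 | intermediate
3 | 3-[4-(allyloxy)phenyl]propanal | O=CCCc1ccc(OCC=C)cc1 | intermediate
4 | dimethyl malonate | COC(=O)CC(=O)OC | starting material
5 | dimethyl 2-{3-[4-(allyloxy)phenyl]propylidene}malonate | COC(=O)C(=CCCc1ccc(OCC=C)cc1)C(=O)OC | intermediate
6 | 6-methylhept-5-en-2-one | CC(=O)CCC=C(C)C | starting material
7 | lithium 6-methylhepta-1,5-dien-2-olate | [Li]OC(=C)CCC=C(C)C | intermediate (not isolated)
8 | dimethyl 2-{1-[4-(allyloxy)phenyl]-9-methyl-5-oxodec-8-en-3-yl}malonate (racemic, one enantiomer drawn; present as its malonate enolate) | COC(=O)C(C(=O)OC)[C@@H](CCc1ccc(OCC=C)cc1)CC(=O)CCC=C(C)C | intermediate (not isolated)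
9 | methyl trans-2-hydroxy-4-oxo-3-(3-methylbut-2-enyl)-6-{2-[4-(allyloxy)phenyl]ethyl}cyclohex-2-ene-1-carboxylate (racemic, one enantiomer drawn; enol form of the 2,4-dioxo ester) | COC(=O)[C@H]1C(O)=C(CC=C(C)C)C(=O)C[C@@H]1CCc1ccc(OCC=C)cc1 | intermediate
10 | methyl 2-hydroxy-4-oxo-1-(phenylselanyl)-3-(3-methylbut-2-enyl)-6-{2-[4-(allyloxy)phenyl]ethyl}cyclohex-2-ene-1-carboxylate (PhSe trans to the arylethyl group; racemic, one enantiomer drawn) | COC(=O)[C@]1([Se]c2ccccc2)C(O)=C(CC=C(C)C)C(=O)C[C@@H]1CCc1ccc(OCC=C)cc1 | intermediate
11 | methyl 2-hydroxy-4-oxo-1-(phenylseleninyl)-3-(3-methylbut-2-enyl)-6-{2-[4-(allyloxy)phenyl]ethyl}cyclohex-2-ene-1-carboxylate (selenoxide of 10; mixture at selenium) | COC(=O)[C@]1([Se](=O)c2ccccc2)C(O)=C(CC=C(C)C)C(=O)C[C@@H]1CCc1ccc(OCC=C)cc1 | intermediate (not isolated)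
12 | methyl 2,4-dihydroxy-3-(3-methylbut-2-enyl)-6-{2-[4-(allyloxy)phenyl]ethyl}benzoate | COC(=O)c1c(O)c(CC=C(C)C)c(O)cc1CCc1ccc(OCC=C)cc1 | intermediate
13 | 3-methylbut-2-enal | CC(C)=CC=O | starting material
14 | methyl 6-hydroxy-5-(3-methylbut-2-enyl)-3-(3-methylbut-2-enylidene)-4-oxo-2-{2-[4-(allyloxy)phenyl]ethyl}cyclohexa-1,5-diene-1-carboxylate (ortho-quinone methide; exocyclic geometry not fixed) | COC(=O)C1=C(CCc2ccc(OCC=C)cc2)C(=CC=C(C)C)C(=O)C(CC=C(C)C)=C1O | intermediate (not isolated)
15 | methyl 7-hydroxy-2,2-dimethyl-8-(3-methylbut-2-enyl)-5-{2-[4-(allyloxy)phenyl]ethyl}-2H-chromene-6-carboxylate | COC(=O)c1c(O)c(CC=C(C)C)c2c(c1CCc1ccc(OCC=C)cc1)C=CC(C)(C)O2 | intermediate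
16 | methyl 7-hydroxy-5-[2-(4-hydroxyphenyl)ethyl]-2,2-dimethyl-8-(3-methylbut-2-enyl)-2H-chromene-6-carboxylate | COC(=O)c1c(O)c(CC=C(C)C)c2c(c1CCc1ccc(O)cc1)C=CC(C)(C)O2 | target

## Step count and risk

Total: 8 steps. Longest linear sequence: 8 steps (1 → 16); 4, 6 and 13 enter as purchased building blocks.

**Step 4 (key step).**
- Most likely failure: proton transfer from the acidic γ-CH2 of 5 to enolate 7 in place of conjugate addition. Partial formation of the internal enolate of 6 is the second risk; it would add and then close through the methyl carbon to a regioisomeric dione.
- Fallback: it changes the Michael bond from C4a–C5 to C5–C6, sets out from aldehyde 3 and returns at 9. Enolate 7 is added to 3 at −78 °C in an aldol reaction to give 1-[4-(allyloxy)phenyl]-3-hydroxy-9-methyldec-8-en-5-one F1. Mesylation and elimination (MsCl, Et3N, then DBU) give (E)-1-[4-(allyloxy)phenyl]-9-methyldeca-3,8-dien-5-one F2. Malonate 4 with NaOMe in methanol at reflux then adds to the enone and the resulting 8 closes to 9, as in the classical malonate–enone cyclohexanedione synthesis.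

**Step 6 (with the selenide from step 5).**
- Most likely failure: addition of electrophilic selenium by-products or of peracid to the prenyl or allyl alkene, because three nucleophilic sites (selenide, trisubstituted alkene, dione enol) compete for the oxidant. Incomplete dianion formation in step 5 would also deliver selenium to C8.
- Fallback: it avoids any external oxidant, sets out from 9 and returns at 12. The dianion of 9 (LiN(i-Pr)2, 2.2 equiv, THF) is treated at −78 °C with N-tert-butylbenzenesulfinimidoyl chloride. The C6 adduct, methyl 1-(N-tert-butyl-S-phenylsulfinimidoyl)-2-hydroxy-4-oxo-3-(3-methylbut-2-enyl)-6-{2-[4-(allyloxy)phenyl]ethyl}cyclohex-2-ene-1-carboxylate F3, is not isolated. Its nitrogen removes C5–H intramolecularly below room temperature, and tautomerisation gives 12 directly.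

**Step 7.**
- Most likely failure: sluggish C-attack at C4a, which is ortho to the arylethyl chain and sits on an ester-deactivated ring, so that self-condensation of the enal takes over.
- Fallback: it replaces the intermolecular C–C bond formation by an O-alkylation and a sigmatropic shift, sets out from 12 and returns at 15. The non-chelated C8a hydroxyl is alkylated with 3-chloro-3-methylbut-1-yne (CuCl2 cat., DBU, MeCN, 0 °C) to give methyl 2-hydroxy-4-[(2-methylbut-3-yn-2-yl)oxy]-3-(3-methylbut-2-enyl)-6-{2-[4-(allyloxy)phenyl]ethyl}benzoate F4. Heating in xylene at about 140 °C should bring about propargyl Claisen rearrangement to C4a, hydrogen shift to 14 and electrocyclisation to 15. This temperature is below that at which the allyl aryl ether rearranges.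

**Step 8.**
- Most likely failure: allyl transfer from the π-allyl palladium intermediate to the resorcinol nucleus or its oxygens, or slow ionisation of the allylic C2–O1 bond of ring B.
- Fallback: it avoids π-allyl palladium, sets out from 15 and returns at 16. The allyl ether is isomerised with hydrogen-activated [Ir(cod)(PMePh2)2]PF6 in THF at room temperature to methyl 7-hydroxy-2,2-dimethyl-8-(3-methylbut-2-enyl)-5-(2-{4-[(E)-prop-1-enyloxy]phenyl}ethyl)-2H-chromene-6-carboxylate F5. The enol ether is then hydrolysed with dilute HCl in aqueous acetone at room temperature, conditions under which the trisubstituted prenyl alkene should not be protonated.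

## Further compounds

F1 | step 4 | 1-[4-(allyloxy)phenyl]-3-hydroxy-9-methyldec-8-en-5-one (racemic) | C=CCOc1ccc(CCC(O)CC(=O)CCC=C(C)C)cc1
F2 | step 4 | (E)-1-[4-(allyloxy)phenyl]-9-methyldeca-3,8-dien-5-one | C=CCOc1ccc(CC/C=C/C(=O)CCC=C(C)C)cc1
F3 | step 6 | methyl 1-(N-tert-butyl-S-phenylsulfinimidoyl)-2-hydroxy-4-oxo-3-(3-methylbut-2-enyl)-6-{2-[4-(allyloxy)phenyl]ethyl}cyclohex-2-ene-1-carboxylate (sulfur trans to the arylethyl group; racemic, one enantiomer drawn) | COC(=O)[C@]1(S(=NC(C)(C)C)c2ccccc2)C(O)=C(CC=C(C)C)C(=O)C[C@@H]1CCc1ccc(OCC=C)cc1
F4 | step 7 | methyl 2-hydroxy-4-[(2-methylbut-3-yn-2-yl)oxy]-3-(3-methylbut-2-enyl)-6-{2-[4-(allyloxy)phenyl]ethyl}benzoate | COC(=O)c1c(O)c(CC=C(C)C)c(OC(C)(C)C#C)cc1CCc1ccc(OCC=C)cc1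
F5 | step 8 | methyl 7-hydroxy-2,2-dimethyl-8-(3-methylbut-2-enyl)-5-(2-{4-[(E)-prop-1-enyloxy]phenyl}ethyl)-2H-chromene-6-carboxylate | COC(=O)c1c(O)c(CC=C(C)C)c2c(c1CCc1ccc(O/C=C/C)cc1)C=CC(C)(C)O2
A1 | alternative 1 | (E)-4-{2,4-bis(methoxymethoxy)-3-(3-methylbut-2-enyl)-6-[2-(4-tert-butyldimethylsilyloxyphenyl)ethyl]phenyl}-2-methylbut-3-en-2-ol | COCOc1cc(CCc2ccc(O[Si](C)(C)C(C)(C)C)cc2)c(/C=C/C(C)(C)O)c(OCOC)c1CC=C(C)C
A2 | alternative 1 | 1-iodo-2,4-bis(methoxymethoxy)-3-(3-methylbut-2-enyl)benzene | COCOc1ccc(I)c(OCOC)c1CC=C(C)C
A3 | alternative 1 | [4-(2-bromoethyl)phenoxy](tert-butyl)dimethylsilane | BrCCc1ccc(O[Si](C)(C)C(C)(C)C)cc1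
A4 | alternative 2 | methyl 7-methoxy-2,2-dimethyl-8-(3-methylbut-2-enyl)-5-[2-(4-tert-butyldimethylsilyloxyphenyl)ethyl]-2H-chromene-6-carboxylate | COC(=O)c1c(OC)c(CC=C(C)C)c2OC(C)(C)C=Cc2c1CCc1ccc(O[Si](C)(C)C(C)(C)C)cc1
A5 | alternative 2 | 6-chloro-7-methoxy-2,2-dimethyl-8-(3-methylbut-2-enyl)-2H-chromene | COc1c(Cl)cc2C=CC(C)(C)Oc2c1CC=C(C)C
A6 | alternative 3 | 7-hydroxy-2,2-dimethyl-8-(3-methylbut-2-enyl)-5-[2-(4-tert-butyldimethylsilyloxyphenyl)ethyl]-4H-1,3-benzodioxin-4-one | CC1(C)OC(=O)c2c(CCc3ccc(O[Si](C)(C)C(C)(C)C)cc3)cc(O)c(CC=C(C)C)c2O1
A7 | alternative 3 | 6-{1-[4-(tert-butyldimethylsilyloxy)phenyl]-9-methyl-3,5-dioxodec-8-en-6-yl}-2,2-dimethyl-4H-1,3-dioxin-4-one (racemic) | CC1(C)OC(=O)C=C(O1)C(CC=C(C)C)C(=O)CC(=O)CCc1ccc(O[Si](C)(C)C(C)(C)C)cc1
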